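## Retrosynthetic overview

1. C10–Br and the C9 ketone come last: bromide opening and elimination of a 10,11-epoxy ketone, the ketone arising from a C9 silyl ether (1,3-carbonyl transposition C12 → C9).
2. That transposition turns an E-alkylidene built next to a C12 ketone into the 7Z dienone, so C7=C8 is cut to an aldol condensation of (R)-4-silyloxycyclopentenone with a C4–C7 (E)-enal.
3. C12–C13 and the C12 carbinol centre: electroreductive zinc propargylation of the C12 ketone with a C13–C20 skipped-diynyl bromide, anti to the C9 silyloxy group; 14Z,17Z by semi-hydrogenation.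
4. C1–C7: the enal carries C4 inside the γ-lactone of a D-glutamic-acid-derived building block; the lactone is opened to methyl ester and silyl ether mid-route.
5. Rings: the carbocycle is bought and never broken; the only ring events are lactone opening and a transient 10,11-epoxide.

Assumption: both chiral starting materials are bought as single R enantiomers; prostanoid numbering (C1 ester carbon, ring C8–C12, C20 terminal methyl) is used for atom labels.

## Route

Step 1
Reactants: 1 (4R)-4-hydroxycyclopent-2-en-1-one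
Product: 2 (4R)-4-[(triethylsilyl)oxy]cyclopent-2-en-1-one
Conditions: TESCl, imidazole, CH2Cl2, 0 °C
Reagents that add atoms: chlorotriethylsilane, CC[Si](Cl)(CC)CC
Why: Silyl ether formation on a secondary alcohol, which leaves the bought centre (future C9) untouched and installs a group that can later be removed next to a tert-butyldimethylsilyl ether.

Step 2
Reactants: 3 (5R)-5-(hydroxymethyl)oxolan-2-one; 4 (triphenylphosphoranylidene)acetaldehyde
Product: 6 (2E)-3-[(2R)-5-oxooxolan-2-yl]prop-2-enal, via aldehyde 5 (not isolated)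
Conditions: IBX, 4 (1.05 equiv), DMSO, rt
Reagents that add atoms: none
Why: Tandem IBX oxidation–Wittig olefination, in which the labile α-oxy aldehyde is trapped as it forms by the stabilised ylide to give the (E)-enal, the stereocentre (future C4, R) being bought in 3.

Step 3
Reactants: 2 (4R)-4-[(triethylsilyl)oxy]cyclopent-2-en-1-one; 6 (2E)-3-[(2R)-5-oxooxolan-2-yl]prop-2-enal
Product: 9 (4S,5E)-5-{(2E)-3-[(2R)-5-oxooxolan-2-yl]prop-2-en-1-ylidene}-4-[(triethylsilyl)oxy]cyclopent-2-en-1-one, via aldol adduct 7 (not isolated), via mesylate 8 (not isolated)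
Conditions: LiN(iPr)2 (LDA), THF, −78 °C; 6, −78 °C; then MsCl, Et3N, −78 → 0 °C
Reagents that add atoms: none
Why: Kinetic α′-enolate aldol addition, mesylation and E1cB elimination (aldol condensation) place C6 anti to the C12 carbonyl and cis to the CH(OSiEt3) carbon, as in aldol condensations that give (12E)-alkylidene cyclopentenone prostaglandins; C5=C6 keeps the E geometry of 6, no stereocentre is formed, and the silyloxy carbon changes descriptor from R to S only because its neighbour becomes sp2.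

Step 4
Reactants: 10 but-1-yne; 11 1,4-dibromobut-2-yne
Product: 13 1-bromoocta-2,5-diyne, via but-1-yn-1-ylmagnesium bromide 12 (not isolated)
Conditions: EtMgBr, THF, 0 → 40 °C; then CuBr (5 mol %), 11 (3 equiv), THF, −20 °C → rt
Reagents that add atoms: none
Why: Copper-catalysed SN2 coupling of an alkynyl Grignard reagent with a propargylic bromide (classical skipped-diyne synthesis), excess 11 holding the reaction at mono-substitution.

Step 5
Reactants: 9 (4S,5E)-5-{(2E)-3-[(2R)-5-oxooxolan-2-yl]prop-2-en-1-ylidene}-4-[(triethylsilyl)oxy]cyclopent-2-en-1-one; 13 1-bromoocta-2,5-diyne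
Product: 15 (1R,4S,5E)-1-(octa-2,5-diyn-1-yl)-5-{(2E)-3-[(2R)-5-oxooxolan-2-yl]prop-2-en-1-ylidene}-4-[(triethylsilyl)oxy]cyclopent-2-en-1-ol, via allenylzinc bromide 14 (not isolated)
Conditions: undivided cell, Zn anode, Ni-foam cathode, ZnBr2 (0.2 equiv), Bu4NBr (0.1 M), THF–DMF 4:1, 0 °C, 4 mA cm−2, 13 (1.5 equiv) added over 3 h, 2.5 F per mol of 13; pH 7 phosphate work-up
Reagents that add atoms: none
Why: Proposed new method: a sacrificial-anode electroreductive Barbier propargylation that delivers the whole C13–C20 skipped diyne in one step; divalent zinc released at the anode is plated at the cathode as highly active zerovalent zinc (the cathode stays near the divalent/zerovalent zinc couple, about −1 V versus SCE, positive of the dienone reduction wave), which inserts into the propargylic C–Br bond of 13 to give allenylzinc bromide 14 at low steady-state concentration; 14 adds to the C12 ketone of 9 through a six-membered SE2′ transition state at its unsubstituted CH2 terminus (the other mode would join a fully substituted allenyl carbon to a hindered ketone), in 1,2-fashion and anti to the C9 triethylsilyloxy group, which sets the C12 carbinol centre with C13 trans to the C9 oxygen; the closest known reactions are the zinc Barbier propargylation of ketones with propargyl bromide and sacrificial-anode electroreductive allylation and propargylation of carbonyl compounds, neither shown for a γ-substituted skipped-diynyl bromide or for a 5-alkylidene-4-silyloxycyclopentenone.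

Step 6
Reactants: 15 (1R,4S,5E)-1-(octa-2,5-diyn-1-yl)-5-{(2E)-3-[(2R)-5-oxooxolan-2-yl]prop-2-en-1-ylidene}-4-[(triethylsilyl)oxy]cyclopent-2-en-1-ol
Product: 16 (1R,4S,5E)-1-[(2Z,5Z)-octa-2,5-dien-1-yl]-5-{(2E)-3-[(2R)-5-oxooxolan-2-yl]prop-2-en-1-ylidene}-4-[(triethylsilyl)oxy]cyclopent-2-en-1-ol
Conditions: H2 (1 atm), Lindlar catalyst (Pd on CaCO3 poisoned with Pb(OAc)2), quinoline, EtOAc–hexane, 0 °C → rt, stopped after 2 equiv H2
Reagents that add atoms: none
Why: Lindlar semi-hydrogenation adds H2 syn to each internal alkyne on the poisoned palladium surface to give the 14Z,17Z skipped diene, leaving the more substituted alkenes and the lactone alone.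

Step 7
Reactants: 16 (1R,4S,5E)-1-[(2Z,5Z)-octa-2,5-dien-1-yl]-5-{(2E)-3-[(2R)-5-oxooxolan-2-yl]prop-2-en-1-ylidene}-4-[(triethylsilyl)oxy]cyclopent-2-en-1-ol
Product: 19 methyl (4R,5E,7E,9S,12R,14Z,17Z)-4-[(tert-butyldimethylsilyl)oxy]-12-hydroxy-9-[(triethylsilyl)oxy]prosta-5,7,10,14,17-pentaen-1-oate, via potassium carboxylate 17 (not isolated), via hydroxy ester 18 (not isolated)
Conditions: KOH (1.05 equiv), THF–MeOH–H2O, 0 °C; evaporate; MeI, DMF, 0 °C → rt; then TBSCl, imidazole, rt
Reagents that add atoms: potassium hydroxide, [K+].[OH-]; iodomethane, CI; tert-butyldimethylsilyl chloride, CC(C)(C)[Si](C)(C)Cl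
Why: Lactone saponification, SN2 O-methylation of the carboxylate and silylation of the freed secondary C4 hydroxyl before it can relactonise (the tertiary C12 hydroxyl is too hindered to silylate), with no C4–O bond broken so the bought 4R centre is kept.

Step 8
Reactants: 19 methyl (4R,5E,7E,9S,12R,14Z,17Z)-4-[(tert-butyldimethylsilyl)oxy]-12-hydroxy-9-[(triethylsilyl)oxy]prosta-5,7,10,14,17-pentaen-1-oate
Product: 20 methyl (4R,5E,7E,9S,12R,14Z,17Z)-4-[(tert-butyldimethylsilyl)oxy]-9,12-dihydroxyprosta-5,7,10,14,17-pentaen-1-oate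
Conditions: TBAF (1.1 equiv), AcOH (1.1 equiv), THF, −20 → 0 °C
Reagents that add atoms: none
Why: Buffered fluoride desilylation cleaves a secondary triethylsilyl ether much faster than a secondary tert-butyldimethylsilyl ether, and the near-neutral medium spares the acid-sensitive doubly allylic carbinols.

Step 9
Reactants: 20 methyl (4R,5E,7E,9S,12R,14Z,17Z)-4-[(tert-butyldimethylsilyl)oxy]-9,12-dihydroxyprosta-5,7,10,14,17-pentaen-1-oate
Product: 21 methyl (4R,5E,7Z,12R,14Z,17Z)-4-[(tert-butyldimethylsilyl)oxy]-12-hydroxy-9-oxoprosta-5,7,10,14,17-pentaen-1-oate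
Conditions: MnO2 (activated, excess), CH2Cl2, rt, dark
Reagents that add atoms: none
Why: Allylic oxidation with MnO2 of the only free secondary (doubly allylic) alcohol completes the carbonyl transposition, so that C6, placed anti to the C12 carbonyl in step 3, now lies cis to the C9 carbonyl (7Z without any isomerisation), and the C9 centre that controlled C12 is erased.

Step 10
Reactants: 21 methyl (4R,5E,7Z,12R,14Z,17Z)-4-[(tert-butyldimethylsilyl)oxy]-12-hydroxy-9-oxoprosta-5,7,10,14,17-pentaen-1-oate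
Product: 22 methyl (4R,5E,7Z,10S,11R,12S,14Z,17Z)-4-[(tert-butyldimethylsilyl)oxy]-10,11-epoxy-12-hydroxy-9-oxoprosta-5,7,14,17-tetraen-1-oate
Conditions: t-BuOOH (anhydrous, 1.5 equiv), DBU (1.2 equiv), CH2Cl2, −20 → 0 °C, dark
Reagents that add atoms: tert-butyl hydroperoxide, CC(C)(C)OO
Why: Weitz–Scheffer nucleophilic epoxidation is expected at the endocyclic enone because that is the more electrophilic site of cross-conjugated cyclopentenone prostanoids, attack at C11 keeps the C9/C7=C8/C5=C6 dienone conjugated, and the 12-hydroxyl hydrogen-bonds the peroxide anion (epoxide cis to 12-OH, both new centres being removed in step 11), while isolated alkenes are inert to a nucleophilic oxidant.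

Step 11
Reactants: 22 methyl (4R,5E,7Z,10S,11R,12S,14Z,17Z)-4-[(tert-butyldimethylsilyl)oxy]-10,11-epoxy-12-hydroxy-9-oxoprosta-5,7,14,17-tetraen-1-oate
Product: 25 methyl (4R,5E,7Z,12R,14Z,17Z)-10-bromo-4-[(tert-butyldimethylsilyl)oxy]-12-hydroxy-9-oxoprosta-5,7,10,14,17-pentaen-1-oate, via bromohydrin 23 (not isolated), via mesylate 24 (not isolated)
Conditions: LiBr, AcOH, THF, 0 °C → rt; then Et3N (excess), MsCl, 0 °C
Reagents that add atoms: lithium bromide, [Li+].[Br-]
Why: Bromide opens the α,β-epoxy ketone by SN2 attack at the carbonyl-activated C10 (C11 is neopentyl), and mesylation of the new secondary 11-hydroxyl with E1cB elimination gives the 10-bromo enone (the classical epoxy ketone to α-halo enone conversion), with no electrophilic bromine that would attack the skipped diene.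

Step 12
Reactants: 25 methyl (4R,5E,7Z,12R,14Z,17Z)-10-bromo-4-[(tert-butyldimethylsilyl)oxy]-12-hydroxy-9-oxoprosta-5,7,10,14,17-pentaen-1-oate
Product: 26 methyl (4R,5E,7Z,12R,14Z,17Z)-10-bromo-4,12-dihydroxy-9-oxoprosta-5,7,10,14,17-pentaen-1-oate
Conditions: HF·pyridine, pyridine, THF, 0 °C → rt, dark; NaHCO3 work-up at 0 °C
Reagents that add atoms: none
Why: Buffered HF·pyridine desilylation of the secondary silyl ether avoids the base-induced lactonisation of the γ-hydroxy ester and Michael chemistry of the bromo dienone, and touches no stereocentre or double bond.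

## Compound list

1 | (4R)-4-hydroxycyclopent-2-en-1-one | O=C1C=C[C@H](O)C1 | starting material
2 | (4R)-4-[(triethylsilyl)oxy]cyclopent-2-en-1-one | O=C1C=C[C@H](O[Si](CC)(CC)CC)C1 | intermediate
3 | (5R)-5-(hydroxymethyl)oxolan-2-one | OC[C@H]1CCC(=O)O1 | starting material
4 | (triphenylphosphoranylidene)acetaldehyde | O=CC=P(c1ccccc1)(c1ccccc1)c1ccccc1 | starting material
5 | (2R)-5-oxooxolane-2-carbaldehyde | O=C[C@H]1CCC(=O)O1 | intermediate
6 | (2E)-3-[(2R)-5-oxooxolan-2-yl]prop-2-enal | O=C/C=C/[C@H]1CCC(=O)O1 | intermediate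
7 | (4S)-5-{(2E)-1-hydroxy-3-[(2R)-5-oxooxolan-2-yl]prop-2-en-1-yl}-4-[(triethylsilyl)oxy]cyclopent-2-en-1-one (lithium alkoxide in the flask; mixture at the two new centres) | O=C1C=C[C@H](O[Si](CC)(CC)CC)C1C(O)/C=C/[C@H]2CCC(=O)O2 | intermediate
8 | methanesulfonate of 7 | O=C1C=C[C@H](O[Si](CC)(CC)CC)C1C(OS(C)(=O)=O)/C=C/[C@H]2CCC(=O)O2 | intermediate
9 | (4S,5E)-5-{(2E)-3-[(2R)-5-oxooxolan-2-yl]prop-2-en-1-ylidene}-4-[(triethylsilyl)oxy]cyclopent-2-en-1-one | O=C1C=C[C@H](O[Si](CC)(CC)CC)/C1=C\C=C\[C@H]2CCC(=O)O2 | intermediate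
10 | but-1-yne | CCC#C | starting material
11 | 1,4-dibromobut-2-yne | BrCC#CCBr | starting material
12 | but-1-yn-1-ylmagnesium bromide | CCC#C[Mg]Br | intermediate
13 | 1-bromoocta-2,5-diyne | CCC#CCC#CCBr | intermediate
14 | bromo(octa-1,2-dien-5-yn-3-yl)zinc | C=C=C([Zn]Br)CC#CCC | intermediate
15 | (1R,4S,5E)-1-(octa-2,5-diyn-1-yl)-5-{(2E)-3-[(2R)-5-oxooxolan-2-yl]prop-2-en-1-ylidene}-4-[(triethylsilyl)oxy]cyclopent-2-en-1-ol | CCC#CCC#CC[C@@]1(O)C=C[C@H](O[Si](CC)(CC)CC)/C1=C\C=C\[C@H]2CCC(=O)O2 | intermediate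
16 | (1R,4S,5E)-1-[(2Z,5Z)-octa-2,5-dien-1-yl]-5-{(2E)-3-[(2R)-5-oxooxolan-2-yl]prop-2-en-1-ylidene}-4-[(triethylsilyl)oxy]cyclopent-2-en-1-ol | CC/C=C\C/C=C\C[C@@]1(O)C=C[C@H](O[Si](CC)(CC)CC)/C1=C\C=C\[C@H]2CCC(=O)O2 | intermediate
17 | potassium (4R,5E,7E,9S,12R,14Z,17Z)-4,12-dihydroxy-9-[(triethylsilyl)oxy]prosta-5,7,10,14,17-pentaen-1-oate | CC/C=C\C/C=C\C[C@@]1(O)C=C[C@H](O[Si](CC)(CC)CC)/C1=C\C=C\[C@H](O)CCC(=O)[O-].[K+] | intermediate
18 | methyl (4R,5E,7E,9S,12R,14Z,17Z)-4,12-dihydroxy-9-[(triethylsilyl)oxy]prosta-5,7,10,14,17-pentaen-1-oate | CC/C=C\C/C=C\C[C@@]1(O)C=C[C@H](O[Si](CC)(CC)CC)/C1=C\C=C\[C@H](O)CCC(=O)OC | intermediate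
19 | methyl (4R,5E,7E,9S,12R,14Z,17Z)-4-[(tert-butyldimethylsilyl)oxy]-12-hydroxy-9-[(triethylsilyl)oxy]prosta-5,7,10,14,17-pentaen-1-oate | CC/C=C\C/C=C\C[C@@]1(O)C=C[C@H](O[Si](CC)(CC)CC)/C1=C\C=C\[C@H](O[Si](C)(C)C(C)(C)C)CCC(=O)OC | intermediate
20 | methyl (4R,5E,7E,9S,12R,14Z,17Z)-4-[(tert-butyldimethylsilyl)oxy]-9,12-dihydroxyprosta-5,7,10,14,17-pentaen-1-oate | CC/C=C\C/C=C\C[C@@]1(O)C=C[C@H](O)/C1=C\C=C\[C@H](O[Si](C)(C)C(C)(C)C)CCC(=O)OC | intermediate
21 | methyl (4R,5E,7Z,12R,14Z,17Z)-4-[(tert-butyldimethylsilyl)oxy]-12-hydroxy-9-oxoprosta-5,7,10,14,17-pentaen-1-oate | CC/C=C\C/C=C\C[C@@]1(O)C=CC(=O)/C1=C\C=C\[C@H](O[Si](C)(C)C(C)(C)C)CCC(=O)OC | intermediate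
22 | methyl (4R,5E,7Z,10S,11R,12S,14Z,17Z)-4-[(tert-butyldimethylsilyl)oxy]-10,11-epoxy-12-hydroxy-9-oxoprosta-5,7,14,17-tetraen-1-oate (epoxide cis to 12-OH; C12 unchanged in space) | CC/C=C\C/C=C\C[C@@]1(O)[C@@H]2O[C@@H]2C(=O)/C1=C\C=C\[C@H](O[Si](C)(C)C(C)(C)C)CCC(=O)OC | intermediate
23 | methyl (4R,5E,7Z,10R,11S,12S,14Z,17Z)-10-bromo-4-[(tert-butyldimethylsilyl)oxy]-11,12-dihydroxy-9-oxoprosta-5,7,14,17-tetraen-1-oate | CC/C=C\C/C=C\C[C@@]1(O)[C@H](O)[C@@H](Br)C(=O)/C1=C\C=C\[C@H](O[Si](C)(C)C(C)(C)C)CCC(=O)OC | intermediate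
24 | methyl (4R,5E,7Z,10R,11S,12S,14Z,17Z)-10-bromo-4-[(tert-butyldimethylsilyl)oxy]-12-hydroxy-11-[(methylsulfonyl)oxy]-9-oxoprosta-5,7,14,17-tetraen-1-oate | CC/C=C\C/C=C\C[C@@]1(O)[C@H](OS(C)(=O)=O)[C@@H](Br)C(=O)/C1=C\C=C\[C@H](O[Si](C)(C)C(C)(C)C)CCC(=O)OC | intermediate
25 | methyl (4R,5E,7Z,12R,14Z,17Z)-10-bromo-4-[(tert-butyldimethylsilyl)oxy]-12-hydroxy-9-oxoprosta-5,7,10,14,17-pentaen-1-oate | CC/C=C\C/C=C\C[C@@]1(O)C=C(Br)C(=O)/C1=C\C=C\[C@H](O[Si](C)(C)C(C)(C)C)CCC(=O)OC | intermediate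
26 | methyl (4R,5E,7Z,12R,14Z,17Z)-10-bromo-4,12-dihydroxy-9-oxoprosta-5,7,10,14,17-pentaen-1-oate | CC/C=C\C/C=C\C[C@@]1(O)C=C(Br)C(=O)/C1=C\C=C\[C@H](O)CCC(=O)OC | target

## Step count and risks

Total: 12 steps. Longest linear sequence: 10 steps (3 → 6 → 9 → 15 → 16 → 19 → 20 → 21 → 22 → 25 → 26; the branch from 1 is equally long).

Step 5 (the proposed new step) may give the allenic carbinol regioisomer, reduce the dienone, or show poor facial selectivity. The fallback uses known chemistry and sets out from 9. A zinc Barbier reaction with propargyl bromide (C#CCBr; Zn dust, THF, 0 °C) gives, with established homopropargyl selectivity and anti to the silyloxy group, the terminal alkyne (1R,4S,5E)-5-{(2E)-3-[(2R)-5-oxooxolan-2-yl]prop-2-en-1-ylidene}-1-(prop-2-yn-1-yl)-4-[(triethylsilyl)oxy]cyclopent-2-en-1-ol F2. Copper-mediated coupling of F2 with 1-bromopent-2-yne (CCC#CCBr; CuI, NaI, Cs2CO3, DMF, rt) then forms the skipped diyne and comes back to the route at 15.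

Step 3 may fail through loss of silyloxide from the lithium enolate (the leaving group is β to the enolate carbon) or through self-condensation of 2. The fallback sets out from 2 and avoids a basic enolate. TMSOTf and Et3N give the silyl dienol ether triethyl{[(1S)-3-[(trimethylsilyl)oxy]cyclopenta-2,4-dien-1-yl]oxy}silane F1. A Mukaiyama aldol addition of F1 to 6 (BF3·OEt2, CH2Cl2, −78 °C) comes back to the route at 7 as the free aldol, which is mesylated and eliminated (MsCl, Et3N) through 8 to 9.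

Step 10 may epoxidise the exocyclic enone instead, or scramble the 7Z geometry through reversible peroxide addition at C7. The fallback sets out from 21 and uses a removable sulfonyl group to mark C11. PhSO2Na with AcOH (THF–MeOH, rt) adds reversibly to give the thermodynamic endocyclic adduct, which keeps the dienone conjugated: methyl (4R,5E,7Z,12S,14Z,17Z)-4-[(tert-butyldimethylsilyl)oxy]-12-hydroxy-9-oxo-11-(phenylsulfonyl)prosta-5,7,14,17-tetraen-1-oate F3. PhNMe3Br3 (THF, 0 °C), a ketone-selective brominating agent, brominates the only enolisable α-carbon (C10) to give methyl (4R,5E,7Z,12S,14Z,17Z)-10-bromo-4-[(tert-butyldimethylsilyl)oxy]-12-hydroxy-9-oxo-11-(phenylsulfonyl)prosta-5,7,14,17-tetraen-1-oate F4. Et3N then eliminates benzenesulfinate (E1cB) and comes back to the route at 25, bypassing 22–24.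

Further compounds
F1 | step 3 | triethyl{[(1S)-3-[(trimethylsilyl)oxy]cyclopenta-2,4-dien-1-yl]oxy}silane | C[Si](C)(C)OC1=C[C@@H](O[Si](CC)(CC)CC)C=C1
F2 | step 5 | (1R,4S,5E)-5-{(2E)-3-[(2R)-5-oxooxolan-2-yl]prop-2-en-1-ylidene}-1-(prop-2-yn-1-yl)-4-[(triethylsilyl)oxy]cyclopent-2-en-1-ol | C#CC[C@@]1(O)C=C[C@H](O[Si](CC)(CC)CC)/C1=C\C=C\[C@H]2CCC(=O)O2
F3 | step 10 | methyl (4R,5E,7Z,12S,14Z,17Z)-4-[(tert-butyldimethylsilyl)oxy]-12-hydroxy-9-oxo-11-(phenylsulfonyl)prosta-5,7,14,17-tetraen-1-oate (C11 epimers) | CC/C=C\C/C=C\C[C@@]1(O)C(S(=O)(=O)c2ccccc2)CC(=O)/C1=C\C=C\[C@H](O[Si](C)(C)C(C)(C)C)CCC(=O)OC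
F4 | step 10 | methyl (4R,5E,7Z,12S,14Z,17Z)-10-bromo-4-[(tert-butyldimethylsilyl)oxy]-12-hydroxy-9-oxo-11-(phenylsulfonyl)prosta-5,7,14,17-tetraen-1-oate (C10/C11 epimers) | CC/C=C\C/C=C\C[C@@]1(O)C(S(=O)(=O)c2ccccc2)C(Br)C(=O)/C1=C\C=C\[C@H](O[Si](C)(C)C(C)(C)C)CCC(=O)OC
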